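## Structural features

The target 32 is a germacranolide: a ten-membered carbocycle (C1–C10) to which an α-methylene-γ-butyrolactone (O6, C12, C11=C13) is trans-fused at C6–C7. Four contiguous stereocentres alternate across the ring faces: C5 (S, free hydroxyl), C6 (S, lactone oxygen), C7 (R, C11 arm) and C8 (S, tiglate), i.e. 5,6-threo, 6,7-trans, 7,8-trans. The other half of the ring is a cross-conjugated dienone, C10(C14)=C1–C2(=O)–C3=C4(C15), in which both trisubstituted alkenes are cis within the ring (1(10)Z, 3Z). Fragile elements are the exocyclic acrylate (Michael acceptor, can slip into the ring), the dienone (γ-deprotonation, conjugate addition, geometric isomerisation), the (Z)-γ-hydroxy enone C5–OH/C2=O, the tiglate, and the O5/O6/O8 array across which acyl groups can migrate. The real difficulty is less any single stereocentre than joining a strained medium ring that holds two cis trisubstituted alkenes to the dense O5–O6–C7–O8 array, and closing that ring without disturbing either. The key step exploits the 1,5-relationship of O6 (on C6) and the methyl-bearing C10 through C7–C8(O)–C9: O6, C6, C7, C8, C9, C10 form the tetrahydropyranone ring, and C6–C10 with C1 and C5 the cycloheptenone ring, of a 2-methylfuran/2-oxyallyl [4+3] adduct whose ether bridge is O6.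

## Logic of the disconnections

32 ⇒ 31. No skeletal bond is cut; the C2 ketone is taken back to a carbinol so that the last C–C bond can come from a carbonyl addition. The gain is that the dienone, the most base- and nucleophile-sensitive element, exists only after the final step. The demand is an oxidant that takes the doubly allylic C2 carbinol and leaves the C5 carbinol.

31 ⇒ 30. The C2–C3 bond is cut between the carbinol carbon and a vinyl carbon, giving a C3 vinyl iodide and a C2 enal in one chain. The cut lies between two halves that each already hold one cis alkene, and chromium/nickel coupling tolerates hydroxyl, esters and the acrylate. The ring becomes an open chain in which both alkene geometries and all four stereocentres are settled. The demand is a ten-membered closure at high dilution without help from a bridge.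

30 ⇒ 29. No bond is cut; the C1=C10 π bond is turned from Z back to E. The reason is that an open-chain elimination cannot be made to place the formyl group cis to C9, so the geometry is adjusted afterwards. The gain is that the precursor may be whatever isomer mixture the elimination delivers. The demand is an isomerisation that acts on the enal alone and leaves the Z C3–I bond, the acrylate and the tiglate as they are.

29 ⇒ 27. The C1=C10 alkene is traced back to the C10–O6 ether bond and a C1–H, and the O6–C12 lactone to an O5–C12 lactone (retro-oxa-Michael opening from the C2 aldehyde, then 1,2-acyl shift). The pyran is opened before the ten-membered ring is closed because an oxygen-bridged eight-membered ring spanning the diaxial C6/C10 positions can hold the C5 oxygen only anti to O6 (the 5-epimer) and would expel O6 anti to H1 to give a trans C1=C10 bond. The gain is the intact pyran of the cycloadduct, with O5 and C12 protecting each other. The demand is that elimination and acyl shift outrun base-induced damage to the acrylate.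

27 ⇒ 26 ⇒ 25. The C3–I bond is traced to C3–Si (retentive iododesilylation) and the C2 aldehyde to a methyl enol ether. Both carry a reactive group in latent form through the basic steps. The demand is that silicon stand cis to C5 from the outset and that the enol ether be unmasked by acid only after the last base-labile operation.

25 ⇒ 22 + 23, and 22 ⇒ 21. The tiglate C–O bond at O8 is cut, and the free C8 hydroxyl is traced to its triethylsilyl ether. The ester is placed after the last strong base and before the C5 hydroxyl is uncovered, so O8 and O5 never compete. The demand is acylation of a hindered secondary alcohol without touching the enol ether.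

21 ⇒ 18. The C11=C13 bond is cut (aminomethylation, quaternisation, elimination). It is placed here because the molecule then carries no carbonyl other than the lactone. The demand is clean enolate formation next to C7.

18 ⇒ 16. The C1=C2 bond is cut (Wittig) and the O5–C12 lactone bond opened. One carbon is added at the neopentyl C1 aldehyde, and the C5 alkoxide released from the lactol is used to close the lactone. The demand is a base that does not trigger 1,4-silyl migration from C3 to O5.

16 ⇒ 10 + 13, and 13 ⇒ 11 + 12. The C4–C5 bond is cut to a C5 aldehyde and a 2-metallated 1-silylpropene, itself from syn-silylstannation of the alkyne. Reagents that add hydrogen and the C5 carbon syn across a silylpropyne would put silicon trans to C5 and lead to the E iodide; syn addition of Si–Sn puts silicon cis to the metal. The gain is C3, C4 and C15 in one reagent of defined geometry. The demand is chelation control at C5 (5,6-syn) and preference for the C5 aldehyde over the neopentyl C1 aldehyde.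

10 ⇒ 9. C1 and C5 are rejoined as the cis alkene of the bicycle (ozonolysis forward). The gain is a cis-2,6-disubstituted oxane with both arms at the aldehyde level; the demand is that the dialdehyde be used at once.

9 ⇒ 8 ⇒ 7 ⇒ 6 ⇒ 5. These are functional-group changes only: C8 silyl ether from the alcohol, alcohol from the ketone, C12 ester from acid from aldehyde. The demand is the equatorial C8 alcohol, which kinetic hydride delivery does not give.

5 ⇒ 1 + 4. C6–C7 and C9–C10 are cut, opening the cycloheptenone and the oxygen-bridged pyranone together. Two achiral partners then supply C6–C10, C11, C12, C14, C1 and C5 with O6 attached. The demand is catalyst control of C7 and C6, regiochemistry that puts the methyl group on C10, and ring closure faster than rearomatisation.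

4 ⇒ 3 ⇒ 1. The silyl enol ether is traced to the methyl ketone, and the keto-enal to oxidative opening of the furan. Both cycloaddition partners thus come from 1.

## Other disconnections considered

Alternative 1: The cut is the C5–C10 bond of a cis-fused decalin. Forward, the C5 alkoxide of a 5-hydroxy 1-sulfonate pushes out the leaving group with cleavage of C5–C10 (Wharton–Grob fragmentation), giving the ten-membered trienone A1 with C5 as ketone and Z C1=C10.
- In its favour: the medium ring is unveiled rather than closed, so there is no entropic penalty, and here it is the better of the two plans compared with the macrocyclisation of 30. The C1=C10 geometry follows stereospecifically from the anti-periplanar alignment in the ring fusion, which is also better than isomerising and separating enal isomers. The C7 centre can come from the chiral pool, which is equal to catalyst control.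
- Against it here: A1 is redox-transposed (C5 ketone, C2 ether), so C5 must be reduced with control on a flexible ring and C2 deprotected and oxidised. The isopropenyl group must be oxidised at C12 and lactonised in the presence of three other alkenes. The decalin must already carry the oxygenation at C2, C5, C6, C8 and the Z C3=C4 bond.
- Comparison: structurally it builds the carbocycle first and the lactone last, while the chosen plan installs O6, C11 and C12 in its first C–C bond-forming event. Mechanistically a concerted fragmentation is at least as predictable as the cycloaddition. In step count it should be clearly longer than 20.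

Alternative 2: The cut is the C7–C11 and C8–C11 bonds of a cyclopropane and then the C8–O bond. Forward, a carbene from the O6 diazomalonate (Rh2(OAc)4 type catalyst) adds to the cis C7=C8 alkene to give lactone-fused cyclopropane A2, which tiglate opens at C8 with inversion; ester cleavage and decarboxylative methylenation follow.
- In its favour: lactone, C7, C8 and the tiglate C–O bond arise in two steps, with facial control by the tether. The tiglate enters as a nucleophile, so no protecting-group exchange at O8 is needed, which is better than steps 13 and 14. Decarboxylative methylenation is milder than enolate methylenation, which is also better.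
- Against it here: the precursor is an already closed all-cis cyclodecatrienone, so ring formation, the hardest part, is left unsolved. The carbene has C–H insertion and enone alkenes as alternatives. Opening a cyclopropane that lacks a donor group with a weak carboxylate at secondary C8 has little precedent and would need Lewis-acid forcing next to a dienone.
- Comparison: structurally elegant at C7/C8, and equal on absolute control if C6 is set earlier. Mechanistically its second step is the least secure of all the plans. In step count it could be shorter after the ring, but not overall.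

Alternative 3: The cut is C1–C2 and C2–C3, with carbon monoxide as C2. Forward, zerovalent palladium inserts into the C3–I bond, takes up CO, and the acyl–palladium couples with a C1 vinylstannane to close the ring as A3, the 5-O-silyl ether of 32.
- In its favour: both alkene geometries are fixed beforehand in open-chain vinyl iodide and vinylstannane, which is better than the chosen plan at C1=C10. The ketone forms directly with no oxidation, which is equal or better. One deprotection then ends the synthesis, giving better endgame convergence.
- Against it here: carbonylative closure of a ten-membered dienone must beat direct coupling to a nine-membered diene and protodestannylation. The acrylate is a Heck acceptor. The open-chain precursor needs C5–C8 set by separate asymmetric steps.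
- Comparison: the ring closure is as uncertain as step 19 (equal). Structurally the chosen plan gains three stereocentres and two rings in one catalytic step. The step count is expected to be similar.

Key step: step 3

Remark on the chemistry: the cycloaddition is assumed to follow the compact topology usual for furan/oxyallyl pairs, so the C11 arm of 5 is equatorial as formed; the enantiomer of the amine salt is taken to be the one that, by shielding the E-iminium ion in the β-attack, delivers the required C7 configuration.
Remark on the chemistry: the open-chain enal is assumed to favour the E geometry at thermal equilibrium, as 3-methylalk-2-enals do; the Z geometry is therefore set by a separate step after the bridge opening.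
Remark on the chemistry: the cis C1=C10 isomer is assumed to be the more stable one in the ten-membered dienone; this is used only in fallbacks.

## Route

Step 1
Reactants: 1 2-methylfuran
Product: 3 (E)-4-oxopent-2-enal, via (Z)-4-oxopent-2-enal 2 (not isolated)
Conditions: NBS, NaHCO3, acetone/H2O, −20 °C; then pyridine, rt; used promptly
Reagents that add atoms: water, O
Why: Oxidative furan ring opening (bromonium formation, water addition, collapse to the cis ene-dicarbonyl) followed by base-mediated cis-to-trans isomerisation of the electron-poor alkene to the thermodynamic E keto-enal.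

Step 2
Reactants: 3 (E)-4-oxopent-2-enal
Product: 4 (E)-4-(triethylsilyloxy)penta-2,4-dienal
Conditions: Et3SiOTf, Et3N, Et2O, 0 °C
Reagents that add atoms: triethylsilyl trifluoromethanesulfonate, CC[Si](CC)(CC)OS(=O)(=O)C(F)(F)F
Why: Soft enolisation and O-silylation (silyl enol ether formation); only the methyl ketone has enolisable hydrogens, so the 2-silyloxydiene forms regiospecifically and the E alkene is untouched.

Step 3
Reactants: 1 2-methylfuran (5 equiv), 4 (E)-4-(triethylsilyloxy)penta-2,4-dienal
Product: 5 (1R,2S,5R)-5-methyl-2-(2-oxoethyl)-8-oxabicyclo[3.2.1]oct-6-en-3-one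
Conditions: cis-5-benzyl-2-tert-butyl-3-methylimidazolidin-4-one·CF3CO2H (20 mol%) of the handedness required for 5, CH2Cl2, −78 °C; aqueous NaHCO3; chromatography to remove any C7 epimer
Reagents that add atoms: water, O
Why: The amine salt condenses with the aldehyde of 4 to an E-iminium ion that is also a 1-amino-3-silyloxypentadienyl (vinylogous 2-oxyallyl) cation; the free α-carbon of 1 attacks its β-carbon (C7) on the face left open by the benzyl group, the resulting oxocarbenium ion is captured at its methyl-bearing carbon (C10) by the silyl enol ether terminus (C9), and loss of silicon plus hydrolysis of the enamine release 5 and the catalyst. The closest known reaction type is the amine-catalysed [4+3] cycloaddition of 4-silyloxypentadienals with furans, a stepwise relative of the furan/2-oxyallyl cation cycloaddition. The second bond closes both rings in one event: the tetrahydropyranone (O6, C6–C10) by a 6-(enolendo)-endo-trig attack on the C10=O6 oxocarbenium bond, and the cycloheptenone (C6–C10, C1, C5) by the same attack counted as 7-(enolendo)-exo-trig. C7 is set by the catalyst (facial shielding of the iminium ion); C6 is set in the same first bond by the compact, endo-like approach of the furan over the silyloxydiene, which leaves the C11 arm equatorial; C10 is set by the tether, since the enol ether can reach only the face of the oxocarbenium ion on which it hangs. The step needs ring closure faster than loss of H6 (which would rearomatise to the Friedel–Crafts adduct), secured by the low temperature, the non-basic trifluoroacetate and the nucleophilic silyl enol ether; it also needs first attack by the unsubstituted furan α-carbon at the iminium β-carbon, secured by sterics, which puts the methyl group on C10. The C7 arm must not be adjusted by base afterwards: epimerising an axial diastereomer would invert the catalyst-set centre and feed the antipodal series, so any minor epimer is removed here.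

Step 4
Reactants: 5 keto aldehyde
Product: 6 2-[(1R,2S,5R)-5-methyl-3-oxo-8-oxabicyclo[3.2.1]oct-6-en-2-yl]acetic acid
Conditions: NaClO2, NaH2PO4, 2-methylbut-2-ene, t-BuOH/H2O, 0 °C
Reagents that add atoms: sodium chlorite, [Na+].[O-]Cl=O
Why: Pinnick oxidation of the aldehyde via its chlorite adduct; the buffered medium and the hypochlorite scavenger spare the ketone, the strained alkene and the C7 centre.

Step 5
Reactants: 6 keto acid
Product: 7 methyl 2-[(1R,2S,5R)-5-methyl-3-oxo-8-oxabicyclo[3.2.1]oct-6-en-2-yl]acetate
Conditions: MeI, K2CO3, DMF, 0 °C → rt
Reagents that add atoms: iodomethane, CI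
Why: Carboxylate O-alkylation (SN2); C7 is already the equatorial, thermodynamic epimer, so brief carbonate exposure cannot change it.

Step 6
Reactants: 7 keto ester
Product: 8 methyl 2-[3-hydroxy-5-methyl-8-oxabicyclo[3.2.1]oct-6-en-2-yl]acetate (3-OH equatorial)
Conditions: SmI2 (2.5 equiv), i-PrOH, THF, 0 °C → rt
Reagents that add atoms: none
Why: Ketyl (single-electron) reduction under thermodynamic protonation should give the equatorial C8 alcohol trans to the equatorial C7 arm, the outcome established for 8-oxabicyclo[3.2.1]oct-6-en-3-ones, whereas hydride reagents attack from the open face and give the axial epimer; an unactivated methyl ester is inert to SmI2/alcohol.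

Step 7
Reactants: 8 hydroxy ester
Product: 9 triethylsilyl ether of 8
Conditions: Et3SiCl, imidazole, DMF, 0 °C
Reagents that add atoms: chlorotriethylsilane, CC[Si](Cl)(CC)CC
Why: Silylation of the secondary alcohol, done at once so that the γ-hydroxy ester cannot close to an 8,12-lactone; the ether survives every basic step up to step 13.

Step 8
Reactants: 9 silyl ether
Product: 10 methyl 2-[2,6-diformyl-6-methyl-4-(triethylsilyloxy)oxan-3-yl]acetate
Conditions: O3, CH2Cl2, −78 °C; PPh3, −78 °C → rt; used crude
Reagents that add atoms: ozone, [O-][O+]=O
Why: Ozonolysis with reductive work-up cleaves the strained cis alkene to the C1 and C5 aldehydes, which stay cis on the oxane because both bridgehead bonds are retained; non-basic work-up protects the epimerisable C6.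

Step 9
Reactants: 11 propyne, 12 trimethyl(tributylstannyl)silane
Product: 13 (Z)-trimethyl[2-(tributylstannyl)prop-1-en-1-yl]silane
Conditions: Pd(PPh3)4 (2 mol%), THF, 65 °C, sealed tube
Reagents that add atoms: none
Why: Palladium-catalysed silylstannation of a terminal alkyne: the Si–Sn bond adds oxidatively to zerovalent palladium and is delivered syn, silicon to the terminal and tin to the internal carbon, so silicon and tin are cis.

Step 10
Reactants: 10 dialdehyde, 13 silyl stannane
Product: 16 bicyclic lactol of the C5 adduct, via vinyllithium 14 (not isolated), via vinylmagnesium bromide 15 (not isolated)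
Conditions: 13, MeLi, THF, −78 → 0 °C; MgBr2·OEt2, −78 °C; then 10, CH2Cl2/Et2O, −78 °C; aqueous NH4Cl
Reagents that add atoms: none
Why: Tin–lithium exchange with retention, transmetalation to magnesium and chelation-controlled 1,2-addition: magnesium bridges the C5 carbonyl oxygen and ring oxygen O6 and the vinyl group enters anti to C7, setting C5 as S (5,6-syn). The C5 aldehyde on a tertiary carbon should react before the neopentyl C1 aldehyde, and the new alkoxide closes onto C1 as a lactol, which shields that aldehyde from a second addition.

Step 11
Reactants: 16 lactol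
Product: 18 δ-lactone enol ether, via hydroxy ester enol ether 17 (not isolated)
Conditions: Ph3P(CH2OMe)Cl, LiN(SiMe3)2, THF, 0 °C → rt; aqueous NH4Cl; then DBU (0.2 equiv), toluene, 40 °C
Reagents that add atoms: (methoxymethyl)triphenylphosphonium chloride, COC[P+](c1ccccc1)(c1ccccc1)c1ccccc1.[Cl-]
Why: Wittig methoxymethylenation of the open-chain neopentyl aldehyde of the lactol adds C2; the released C5 hydroxyl then lactonises onto the C12 ester (six-membered, cis-fused), which protects O5 and C12 together. A lithium base is used so that the (Z)-γ-silyl allylic alkoxide does not undergo 1,4-silyl (Brook) migration.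

Step 12
Reactants: 18 δ-lactone enol ether
Product: 21 11-methylene δ-lactone, via Mannich base 19 (not isolated), via trimethylammonium iodide 20 (not isolated)
Conditions: LiN(iPr)2, THF, −78 °C; CH2=NMe2 iodide, −78 °C → rt; MeI, CH2Cl2, rt; DBU, rt
Reagents that add atoms: N,N-dimethylmethyleneiminium iodide, C=[N+](C)C.[I-]
Why: Lactone enolate aminomethylation (Mannich), N-quaternisation and Hofmann-type elimination install C13; at this stage the lactone is the only carbonyl, so the strong base meets no enone, aldehyde or tiglate.

Step 13
Reactants: 21 methylene lactone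
Product: 22 C8 alcohol
Conditions: HF·pyridine, pyridine, THF, 0 °C
Reagents that add atoms: none
Why: Fluoride-driven cleavage of the secondary triethylsilyl ether; excess pyridine keeps the medium mild enough for the enol ether, and the vinyl C–Si bond is inert to these conditions.

Step 14
Reactants: 22 C8 alcohol, 23 tiglic acid
Product: 25 8-O-tiglate, via mixed anhydride 24 (not isolated)
Conditions: 23, 2,4,6-trichlorobenzoyl chloride, Et3N, toluene, rt; then 22, DMAP, 40 °C
Reagents that add atoms: none
Why: Yamaguchi esterification: the mixed anhydride is attacked by DMAP at the less hindered tigloyl carbonyl and the acylpyridinium acylates the hindered secondary alcohol; C8 is the only free hydroxyl and the E geometry of the acid is not at risk.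

Step 15
Reactants: 25 tiglate enol ether
Product: 26 C2 aldehyde
Conditions: 1 M HCl, THF, 0 °C → rt
Reagents that add atoms: water, O
Why: Acid hydrolysis of the enol ether (C-protonation, hemiacetal collapse) unmasks the aldehyde only now; the β-alkoxy aldehyde is stable to acid, and lactone, tiglate and vinylsilane tolerate dilute acid.

Step 16
Reactants: 26 vinylsilane aldehyde
Product: 27 (Z)-vinyl iodide aldehyde
Conditions: NIS, (CF3)2CHOH, 0 °C
Reagents that add atoms: N-iodosuccinimide, O=C1CCC(=O)N1I
Why: ipso-Iododesilylation: iodonium attack at C3 gives a β-silyl cation that loses silicon by least motion, so the iodide takes the place of silicon with retention (I cis to C5); the electron-poor acrylate and tiglate alkenes do not compete.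

Step 17
Reactants: 27 vinyl iodide aldehyde
Product: 29 (1(10)E)-enal γ-lactone, via ring-opened δ-lactone enal 28 (not isolated)
Conditions: DBU (1.2 equiv), CH2Cl2, −20 → 0 °C; aqueous NH4Cl; short SiO2 column; 29 taken on together with its Z isomer 30
Reagents that add atoms: none
Why: E1cB (retro-oxa-Michael) elimination: deprotonation at C1 expels O6 from C10, and the freed O6 alkoxide takes the acyl group from the vicinal O5 through a five-membered orthoester (1,2-acyl shift), which trades the δ-lactone for the trans-disubstituted γ-lactone, frees the C5 hydroxyl and makes the opening irreversible. Nothing in the open chain holds the formyl group cis to C9, so the E enal, with the formyl group beside the smaller methyl group, should predominate.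

Step 18
Reactants: 29 (1(10)E)-enal γ-lactone (as the E/Z mixture from step 17)
Product: 30 (1(10)Z)-enal γ-lactone
Conditions: hν (365 nm LED), degassed MeCN (5 mM), Pyrex, 0 °C, to the photostationary state; SiO2 chromatography; recovered 29 re-irradiated
Reagents that add atoms: none
Why: Photochemical E/Z isomerisation of an α,β-unsaturated aldehyde: n→π* excitation gives a twisted excited state that decays to both geometries, so the Z content should rise above its thermal share, and chromatography with re-irradiation of recovered 29 funnels material to 30. At 365 nm the vinyl iodide, the acrylate and the tiglate do not absorb, so the Z C3–I geometry set in step 16 is untouched, which an iodine-atom or thiyl-radical catalyst could not guarantee.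

Step 19
Reactants: 30 (Z)-enal
Product: 31 macrocyclic 2,5-diol (C2 epimers)
Conditions: CrCl2 (10 equiv), NiCl2 (1 mol%), degassed DMSO (2 mM), rt, slow addition
Reagents that add atoms: none
Why: Nozaki–Hiyama–Kishi cyclisation: zerovalent nickel inserts into the C3–I bond, transmetalation gives a vinyl species of trivalent chromium that adds 1,2 to the enal with retention of the Z alkene. The two cis alkenes and the trans-lactone bend the chain toward closure, and free hydroxyl, esters and acrylate are tolerated.

Step 20
Reactants: 31 macrocyclic diol
Product: 32 target, (5S,6S,7R,8S)-5-hydroxy-2-oxo-8-tigloyloxygermacra-1(10)Z,3Z,11(13)-trien-6,12-olide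
Conditions: MnO2 (activated, excess), CH2Cl2, 0 °C → rt
Reagents that add atoms: none
Why: Allylic oxidation on MnO2: the doubly allylic C2 carbinol should react far faster than the C5 carbinol, which is allylic to one alkene only, becomes attached to an electron-poor enone as soon as C2 is oxidised, and is flanked by the acyloxy-bearing C6; both C2 epimers converge.

## Compound list

1 | 2-methylfuran | Cc1ccco1 | starting material
2 | (Z)-4-oxopent-2-enal | CC(=O)/C=C\C=O | intermediate
3 | (E)-4-oxopent-2-enal | CC(=O)/C=C/C=O | intermediate
4 | (E)-4-(triethylsilyloxy)penta-2,4-dienal | C=C(O[Si](CC)(CC)CC)/C=C/C=O | intermediate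
5 | (1R,2S,5R)-5-methyl-2-(2-oxoethyl)-8-oxabicyclo[3.2.1]oct-6-en-3-one (arm equatorial) | O=CC[C@@H]1C(=O)C[C@]2(C)C=C[C@H]1O2 | intermediate
6 | 2-[(1R,2S,5R)-5-methyl-3-oxo-8-oxabicyclo[3.2.1]oct-6-en-2-yl]acetic acid | OC(=O)C[C@@H]1C(=O)C[C@]2(C)C=C[C@H]1O2 | intermediate
7 | methyl 2-[(1R,2S,5R)-5-methyl-3-oxo-8-oxabicyclo[3.2.1]oct-6-en-2-yl]acetate | COC(=O)C[C@@H]1C(=O)C[C@]2(C)C=C[C@H]1O2 | intermediate
8 | methyl 2-[3-hydroxy-5-methyl-8-oxabicyclo[3.2.1]oct-6-en-2-yl]acetate, bicycle as in 7, 3-OH equatorial and trans to the C2 arm | COC(=O)C[C@@H]1[C@@H](O)C[C@]2(C)C=C[C@H]1O2 | intermediate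
9 | triethylsilyl ether of 8 | COC(=O)C[C@@H]1[C@@H](O[Si](CC)(CC)CC)C[C@]2(C)C=C[C@H]1O2 | intermediate
10 | methyl 2-[2,6-diformyl-6-methyl-4-(triethylsilyloxy)oxan-3-yl]acetate; 2-CHO (C5), 6-CHO (C1) and the C3 arm mutually cis, 4-silyloxy trans to them | COC(=O)C[C@@H]1[C@@H](O[Si](CC)(CC)CC)C[C@](C)(C=O)O[C@@H]1C=O | intermediate
11 | propyne | CC#C | starting material
12 | trimethyl(tributylstannyl)silane | C[Si](C)(C)[Sn](CCCC)(CCCC)CCCC | starting material
13 | (Z)-trimethyl[2-(tributylstannyl)prop-1-en-1-yl]silane | C[Si](C)(C)/C=C(/C)[Sn](CCCC)(CCCC)CCCC | intermediate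
14 | (E)-[1-(trimethylsilyl)prop-1-en-2-yl]lithium | [Li]/C(C)=C\[Si](C)(C)C | intermediate
15 | (Z)-[1-(trimethylsilyl)prop-1-en-2-yl]magnesium bromide | C[Si](C)(C)/C=C(/C)[Mg]Br | intermediate
16 | methyl 2-[4-hydroxy-5-methyl-7-(triethylsilyloxy)-2-[(Z)-1-(trimethylsilyl)prop-1-en-2-yl]-3,9-dioxabicyclo[3.3.1]nonan-8-yl]acetate; lactol of O5 on C1 (both anomers), germacrane C5 S, other centres as in 10 | COC(=O)C[C@@H]1[C@@H](O[Si](CC)(CC)CC)C[C@]2(C)C(O)O[C@@H](/C(C)=C\[Si](C)(C)C)[C@H]1O2 | intermediate
17 | methyl 2-[2-[(1S,2Z)-1-hydroxy-2-methyl-3-(trimethylsilyl)prop-2-enyl]-6-(2-methoxyvinyl)-6-methyl-4-(triethylsilyloxy)oxan-3-yl]acetate (ring as in 10, enol ether E/Z) | COC(=O)C[C@@H]1[C@@H](O[Si](CC)(CC)CC)C[C@](C)(C=COC)O[C@@H]1[C@@H](O)/C(C)=C\[Si](C)(C)C | intermediate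
18 | δ-lactone of 17 (O5–C12 bond, six-membered lactone cis-fused to the oxane at C6–C7) | O=C1C[C@@H]2[C@@H](O[Si](CC)(CC)CC)C[C@](C)(C=COC)O[C@@H]2[C@H](/C(C)=C\[Si](C)(C)C)O1 | intermediate
19 | 11-(dimethylaminomethyl) derivative of 18 (C11 epimers) | O=C1C(CN(C)C)[C@@H]2[C@@H](O[Si](CC)(CC)CC)C[C@](C)(C=COC)O[C@@H]2[C@H](/C(C)=C\[Si](C)(C)C)O1 | intermediate
20 | 11-(trimethylammoniomethyl) iodide of 18 | O=C1C(C[N+](C)(C)C)[C@@H]2[C@@H](O[Si](CC)(CC)CC)C[C@](C)(C=COC)O[C@@H]2[C@H](/C(C)=C\[Si](C)(C)C)O1.[I-] | intermediate
21 | 11-methylene δ-lactone (C11=C13), otherwise as 18 | O=C1C(=C)[C@@H]2[C@@H](O[Si](CC)(CC)CC)C[C@](C)(C=COC)O[C@@H]2[C@H](/C(C)=C\[Si](C)(C)C)O1 | intermediate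
22 | C8 alcohol from 21 | O=C1C(=C)[C@@H]2[C@@H](O)C[C@](C)(C=COC)O[C@@H]2[C@H](/C(C)=C\[Si](C)(C)C)O1 | intermediate
23 | tiglic acid, (E)-2-methylbut-2-enoic acid | C/C=C(\C)C(=O)O | starting material
24 | (E)-2-methylbut-2-enoic 2,4,6-trichlorobenzoic anhydride | C/C=C(\C)C(=O)OC(=O)c1c(Cl)cc(Cl)cc1Cl | intermediate
25 | 8-O-tiglate of 22 | O=C1C(=C)[C@@H]2[C@@H](OC(=O)/C(C)=C/C)C[C@](C)(C=COC)O[C@@H]2[C@H](/C(C)=C\[Si](C)(C)C)O1 | intermediate
26 | aldehyde from 25: C10 carries CH3 and CH2CHO (C1–C2) | O=C1C(=C)[C@@H]2[C@@H](OC(=O)/C(C)=C/C)C[C@](C)(CC=O)O[C@@H]2[C@H](/C(C)=C\[Si](C)(C)C)O1 | intermediate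
27 | (Z)-vinyl iodide from 26 (I on C3, cis to C5) | O=C1C(=C)[C@@H]2[C@@H](OC(=O)/C(C)=C/C)C[C@](C)(CC=O)O[C@@H]2[C@H](/C(C)=C\I)O1 | intermediate
28 | ring-opened 6-hydroxy 5,12-δ-lactone enal (C1=C10 formed as E/Z mixture, acyl still on O5) | O=C1C(=C)[C@H]([C@@H](OC(=O)/C(C)=C/C)CC(C)=CC=O)[C@H](O)[C@H](/C(C)=C\I)O1 | intermediate
29 | (1(10)E)-enal: 5-hydroxy-3-iodo-2-oxo-8-tigloyloxy-2,3-seco-germacra-1(10),3,11(13)-trien-6,12-olide, E at C1=C10, Z at C3=C4 | C=C1C(=O)O[C@H]([C@@H](O)/C(C)=C\I)[C@H]1[C@@H](OC(=O)/C(C)=C/C)C/C(C)=C/C=O | intermediate
30 | (1(10)Z)-enal, otherwise as 29 | C=C1C(=O)O[C@H]([C@@H](O)/C(C)=C\I)[C@H]1[C@@H](OC(=O)/C(C)=C/C)C/C(C)=C\C=O | intermediate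
31 | (1(10)Z,3Z)-2,5-dihydroxy-8-tigloyloxygermacra-1(10),3,11(13)-trien-6,12-olide (C2 epimers) | C=C1C(=O)O[C@H]2[C@H]1[C@@H](OC(=O)/C(C)=C/C)C/C(C)=C\C(O)/C=C(/C)[C@@H]2O | intermediate
32 | CNP0230565.1, (5S,6S,7R,8S,1(10)Z,3Z)-5-hydroxy-2-oxo-8-tigloyloxygermacra-1(10),3,11(13)-trien-6,12-olide | C=C1C(=O)O[C@H]2[C@H]1[C@@H](OC(=O)/C(C)=C/C)C/C(C)=C\C(=O)/C=C(/C)[C@@H]2O | target

## Step count and least certain steps

Total: 20 steps. Longest linear sequence: 19 steps (steps 1–8 and 10–20 from 1); step 9 is a one-step side branch.

Step 3 (key step). What may go wrong: loss of the C6 proton from the first-formed cation, so that the furan rearomatises before the second bond closes; first bond formation at the unsubstituted diene terminus, which would reverse the regiochemistry; or weak facial or topological discrimination, lowering enantiomeric or diastereomeric purity. Fallback, setting out from 1 and coming back at 7: a classical oxyallyl-cation [4+3] cycloaddition of 1 with 1,1,3,3-tetrabromoacetone and Zn–Cu couple would give 2,4-dibromo-1-methyl-8-oxabicyclo[3.2.1]oct-6-en-3-one F1. Zn–Cu/NH4Cl in methanol would reduce it to racemic 1-methyl-8-oxabicyclo[3.2.1]oct-6-en-3-one F2. Kinetic enolisation (LiN(iPr)2, −78 °C) at the α-methylene remote from the methyl-bearing bridgehead, alkylation with methyl bromoacetate and DBU equilibration (harmless in a racemate) would give the racemic keto ester F3. Preparative chromatography on a chiral stationary phase would then supply 7.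

Step 10. What may go wrong: competing addition to the C1 aldehyde, or erosion of chelation control so that Felkin–Anh attack gives the 5-epimer. Fallback, setting out from 9 and coming back at 17: ozonolysis of 9 with NaBH4 work-up would give the diol F4. AcCl/2,4,6-collidine at −78 °C would acetylate the less hindered C5 carbinol to the monoacetate F5. TEMPO/PhI(OAc)2 would oxidise the neopentyl carbinol to the C1 aldehyde F6, and methoxymethylenation would give the enol ether acetate F7. K2CO3/MeOH would free the alcohol F8, and a second TEMPO/PhI(OAc)2 oxidation would give the C5 aldehyde F9. F9 has no competing carbonyl and would take up 15 under chelation control to give 17.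

Step 17. What may go wrong: conjugate addition of the freed C5 hydroxyl or of the base to the methylene lactone, migration of the exocyclic alkene into the lactone ring under base, or an acyl shift that stops short. Fallback, setting out from 27 and coming back at 29, replacing the alkoxide cascade by a Lewis-acid opening in which no free alkoxide appears: soft enolisation with Me3SiOTf/Et3N (CH2Cl2, −78 → −20 °C) would convert the aldehyde into its silyl enol ether while the silyl triflate activates the bridging O6, so that the C10–O6 bond breaks and O6 leaves as its silyl ether, giving the 6-O-trimethylsilyl ether of the ring-opened δ-lactone enal F10. Aqueous citric acid in THF would remove the silyl group to give 28, here isolated. Pyridinium p-toluenesulfonate in CH2Cl2 would then complete the 1,2-acyl shift from O5 to O6 under acid and deliver 29, again with its Z isomer, for step 18.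

Step 18. What may go wrong: a photostationary state poor in the Z isomer, photodeconjugation through the dienol of the Z enal, or slow light-induced loss of iodide on repeated recycling. Fallback, setting out from 29 and coming back at 32, moving geometric control from the open chain into the ring: the E enal 29 would be cyclised under the conditions of step 19 to the (1(10)E) diol F11. MnO2 would oxidise it to the (1(10)E) isomer of the target F12. Iodine-catalysed geometric equilibration (I2, 2 mol%, CH2Cl2, visible light), acceptable at this stage because no vinyl iodide remains and because it does not move double bonds out of conjugation, would convert F12 to 32.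

Step 19. What may go wrong: oligomerisation or protodeiodination outrunning the ten-membered closure because the open chain is not preorganised, or geometric leakage of the enal. Fallback, setting out from 10 and coming back at 32, closing the ring on the oxygen bridge instead; this is possible only in the 5-epi series, in which the C5 oxygen points away from the bridge: addition of 14 without magnesium (THF, −100 °C, Felkin–Anh control) would give the 5-epi lactol F13. Repeating steps 11–16 would give in turn the 5-epi δ-lactone enol ether F14, the methylene lactone F15, the alcohol F16, the tiglate F17, the aldehyde F18 and the vinyl iodide F19. CrCl2/NiCl2 would close the eight-membered oxygen-bridged ring across the diaxial C6/C10 positions to the carbinol F20, and MnO2 would give the bridged enone F21. DBU would open the bridge by anti elimination and shift the acyl group, giving the (1(10)E) 5-epi isomer F22; iodine-catalysed equilibration would give 5-epi-32 F23. Mitsunobu inversion at C5 (ClCH2CO2H, PPh3, diisopropyl azodicarboxylate) would give the chloroacetate of natural configuration F24, which thiourea/NaHCO3 would cleave to 32.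

## Further compounds

F1 | step 3 | 2,4-dibromo-1-methyl-8-oxabicyclo[3.2.1]oct-6-en-3-one (diastereomer mixture) | CC12C=CC(O1)C(Br)C(=O)C2Br
F2 | step 3 | racemic 1-methyl-8-oxabicyclo[3.2.1]oct-6-en-3-one | CC12C=CC(O1)CC(=O)C2
F3 | step 3 | racemic methyl 2-[5-methyl-3-oxo-8-oxabicyclo[3.2.1]oct-6-en-2-yl]acetate, relative configuration of 7 (one enantiomer drawn) | COC(=O)C[C@@H]1C(=O)C[C@]2(C)C=C[C@H]1O2
F4 | step 10 | diol: methyl 2-[2,6-bis(hydroxymethyl)-6-methyl-4-(triethylsilyloxy)oxan-3-yl]acetate, configured as 10 | COC(=O)C[C@@H]1[C@@H](O[Si](CC)(CC)CC)C[C@](C)(CO)O[C@@H]1CO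
F5 | step 10 | monoacetate of F4 at the C5 carbinol | COC(=O)C[C@@H]1[C@@H](O[Si](CC)(CC)CC)C[C@](C)(CO)O[C@@H]1COC(C)=O
F6 | step 10 | C1 aldehyde from F5 | COC(=O)C[C@@H]1[C@@H](O[Si](CC)(CC)CC)C[C@](C)(C=O)O[C@@H]1COC(C)=O
F7 | step 10 | methyl enol ether (E/Z) from F6 | COC(=O)C[C@@H]1[C@@H](O[Si](CC)(CC)CC)C[C@](C)(C=COC)O[C@@H]1COC(C)=O
F8 | step 10 | C5 primary alcohol from F7 | COC(=O)C[C@@H]1[C@@H](O[Si](CC)(CC)CC)C[C@](C)(C=COC)O[C@@H]1CO
F9 | step 10 | C5 aldehyde from F8 | COC(=O)C[C@@H]1[C@@H](O[Si](CC)(CC)CC)C[C@](C)(C=COC)O[C@@H]1C=O
F10 | step 17 | 6-O-trimethylsilyl ether of 28 (C1=C10 E/Z mixture, acyl on O5) | O=C1C(=C)[C@H]([C@@H](OC(=O)/C(C)=C/C)CC(C)=CC=O)[C@H](O[Si](C)(C)C)[C@H](/C(C)=C\I)O1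
F11 | step 18 | (1(10)E,3Z)-2,5-dihydroxy-8-tigloyloxygermacra-1(10),3,11(13)-trien-6,12-olide (C2 epimers) | C=C1C(=O)O[C@H]2[C@H]1[C@@H](OC(=O)/C(C)=C/C)C/C(C)=C/C(O)/C=C(/C)[C@@H]2O
F12 | step 18 | (1(10)E) isomer of 32 | C=C1C(=O)O[C@H]2[C@H]1[C@@H](OC(=O)/C(C)=C/C)C/C(C)=C/C(=O)/C=C(/C)[C@@H]2O
F13 | step 19 | 5-epimer of lactol 16 | COC(=O)C[C@@H]1[C@@H](O[Si](CC)(CC)CC)C[C@]2(C)C(O)O[C@H](/C(C)=C\[Si](C)(C)C)[C@H]1O2
F14 | step 19 | 5-epimer of 18 | O=C1C[C@@H]2[C@@H](O[Si](CC)(CC)CC)C[C@](C)(C=COC)O[C@@H]2[C@@H](/C(C)=C\[Si](C)(C)C)O1
F15 | step 19 | 5-epimer of 21 | O=C1C(=C)[C@@H]2[C@@H](O[Si](CC)(CC)CC)C[C@](C)(C=COC)O[C@@H]2[C@@H](/C(C)=C\[Si](C)(C)C)O1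
F16 | step 19 | 5-epimer of 22 | O=C1C(=C)[C@@H]2[C@@H](O)C[C@](C)(C=COC)O[C@@H]2[C@@H](/C(C)=C\[Si](C)(C)C)O1
F17 | step 19 | 5-epimer of 25 | O=C1C(=C)[C@@H]2[C@@H](OC(=O)/C(C)=C/C)C[C@](C)(C=COC)O[C@@H]2[C@@H](/C(C)=C\[Si](C)(C)C)O1
F18 | step 19 | 5-epimer of 26 | O=C1C(=C)[C@@H]2[C@@H](OC(=O)/C(C)=C/C)C[C@](C)(CC=O)O[C@@H]2[C@@H](/C(C)=C\[Si](C)(C)C)O1
F19 | step 19 | 5-epimer of 27 | O=C1C(=C)[C@@H]2[C@@H](OC(=O)/C(C)=C/C)C[C@](C)(CC=O)O[C@@H]2[C@@H](/C(C)=C\I)O1
F20 | step 19 | oxygen-bridged (O6 between C6 and C10) 5-epi 5,12-δ-lactone with the C1–C5 eight-membered ring closed, C2 carbinol (epimers), Z C3=C4 | O=C1C(=C)[C@@H]2[C@@H](OC(=O)/C(C)=C/C)C[C@]3(C)CC(O)/C=C(/C)[C@@H](O1)[C@H]2O3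
F21 | step 19 | C2 ketone from F20 | O=C1C(=C)[C@@H]2[C@@H](OC(=O)/C(C)=C/C)C[C@]3(C)CC(=O)/C=C(/C)[C@@H](O1)[C@H]2O3
F22 | step 19 | (1(10)E) 5-epimer of 32 | C=C1C(=O)O[C@H]2[C@H]1[C@@H](OC(=O)/C(C)=C/C)C/C(C)=C/C(=O)/C=C(/C)[C@H]2O
F23 | step 19 | 5-epimer of 32 | C=C1C(=O)O[C@H]2[C@H]1[C@@H](OC(=O)/C(C)=C/C)C/C(C)=C\C(=O)/C=C(/C)[C@H]2O
F24 | step 19 | 5-O-chloroacetate of 32 | C=C1C(=O)O[C@H]2[C@H]1[C@@H](OC(=O)/C(C)=C/C)C/C(C)=C\C(=O)/C=C(/C)[C@@H]2OC(=O)CCl
A1 | alternative 1 | (1(10)Z,3Z)-8-(tert-butyldimethylsilyloxy)-6-(methoxymethoxy)-2-(4-methoxybenzyloxy)germacra-1(10),3,11-trien-5-one | C=C(C)[C@@H]1[C@@H](O[Si](C)(C)C(C)(C)C)C/C(C)=C\[C@@H](OCc2ccc(OC)cc2)/C=C(/C)C(=O)[C@H]1OCOC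
A2 | alternative 2 | 7,8,11-cyclopropane-fused 11-(tert-butoxycarbonyl) 6,12-lactone of the (1(10)Z,3Z)-2-oxo ten-membered dienone, 5-O-tert-butyldimethylsilyl | CC(C)(C)OC(=O)[C@]12C(=O)O[C@H]3[C@H]1[C@H]2C/C(C)=C\C(=O)/C=C(/C)[C@@H]3O[Si](C)(C)C(C)(C)C
A3 | alternative 3 | 5-O-tert-butyldimethylsilyl ether of 32 | C=C1C(=O)O[C@H]2[C@H]1[C@@H](OC(=O)/C(C)=C/C)C/C(C)=C\C(=O)/C=C(/C)[C@@H]2O[Si](C)(C)C(C)(C)C
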